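# Proposed total synthesis of CNP0148998.1, a (3R)-isoflavan quinone

## Structural features

The target is an isoflavan quinone: a chroman (benzene ring A fused through C4a–C8a to the dihydropyran ring C) whose C3 is bonded to C1′ of a 1,4-benzoquinone (ring B). Ring A is fully differentiated, with OMe on C5, a prenyl group on C6 and a free OH on C7. Ring B has its carbonyls at C2′ and C5′, a prenyl group on C3′, an acidic OH on C4′ and only hydrogen on C6′. C3 (R) is the single stereocentre; it carries H, the two CH2 arms C2 (bound to O1) and C4 (bound to C4a) and ring B, so no neighbouring stereocentre or heteroatom can relay control and the control must be absolute. The fragile parts are: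
- the two prenyl alkenes, each ortho to an OH, which acid closes to dimethylchromans and which exclude hydrogenation;
- the hydroxyquinone, which is sensitive to base, nucleophiles and reductants;
- C3 itself whenever it stands α to a carbonyl and β to the aryloxy oxygen O1.

The real difficulty is the combination of a heteroatom-free stereocentre, the regiochemistry of ring A (prenyl at C6 and not C8, methyl on O5 and not O7) and the four contiguous substituents of ring B. The key step uses the fact that, with CH2OH in place of ring B, C3 becomes the prochiral carbon of a 2-benzylpropane-1,3-diol, while C5 and C8a are the two equivalent ortho carbons of a 4-oxygenated benzyl unit. Closing O1–C8a on one arm then makes ring C and C3 together and leaves a halogen on C5, where the oxygen that later steers the prenyl group to C6 is needed.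

## Logic of the disconnections

**25 to 24.** The O4′–C(CH3)3 and O7–CH2OCH3 bonds are cut. Both oxygens must be masked through the organolithium and thermal steps, and both masks leave under acid in one operation. The forward step must be mild enough to spare two prenyl groups that each sit next to a free OH.

**24 to 23.** Ring B is unfolded by cutting C1′–C2′ and re-joining C2′ to C5′ as a four-membered ring. All four substituents of ring B then come from a cyclobutenone whose substitution is easy to program. The forward step needs six-membered closure and hydrogen transfer to outrun five-membered closure.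

**23 to 16 and 21 (through 22).** The C5′–C6′ bond between a carbonyl carbon and an acetylide carbon is cut. This gives a convergent union of the chroman half with a four-carbon ring B precursor. The acetylide must attack the ketone-like carbonyl next to the C–O-tert-butyl carbon and must not deprotonate the allylic CH2 of 21.

**21 to 17 and 18 (through 19 and 20).** The bond between C3′ and the prenyl CH2 is cut. The prenyl nucleophile must bond through its primary carbon.

**16 to 15 to 14.** The C1′=C6′ bond is cut, so that C6′ arrives as a one-carbon unit, and the aldehyde is returned to the alcohol. C1′ is thus the hydroxymethyl carbon left by the key step. In 15, C3 is α to a carbonyl and β to an aryloxy leaving group, so both forward steps must be non-basic.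

**14 to 13 to 12 to 9 and 11 (11 from 10).** Three bonds are cut in turn: O5–CH3, then C6–C1″ (a retro-[3,3] shift that restores an O5–C bond), then O5–C(tertiary). Since C4a is substituted, C6 is the only ortho position open to a group delivered from O5, and O5 is distinguished from O7 by construction. The forward steps need branched O-allylation, an ortho-only shift, and reaction at the phenol in the presence of a free primary alcohol.

**9 to 7 (through 8).** The C5–O bond is traced back to C5–Br, the bromide that the ring closure leaves behind. The forward step needs a palladium-catalysed borylation that tolerates the free alcohol.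

**7 to 6.** O1–C8a is cut. This removes ring C and the stereocentre together and gives an achiral diol with two enantiotopic arms and two equivalent bromides. The forward step needs a catalyst that selects one arm.

**6 to 5 to 3 and 4.** The two CH2OH groups are returned to esters and the C3–C4 bond is cut. The forward step is a malonate alkylation by a hindered but activated benzylic bromide.

**3 to 2 to 1.** The benzylic C–Br and the O–CH2OCH3 bond are cut. The acetal must survive radical bromination.

## Other disconnections considered

**Alternative 1:** C3–C1′ and the bond from C4 to the oxygen on C2′ are cut. This leads to pterocarpan A1, which would come from 2H-chromene A2 and quinone A3.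

- Forward key step: TiCl2(OiPr)2 with a TADDOL ligand activates A3 as a chelate of tetravalent titanium. C3 of A2 attacks C5 of the quinone, and the benzylic cation at C4 is captured by the neighbouring quinone oxygen to close a cis-fused dihydrobenzofuran. Reductive cleavage of that benzylic C–O bond, debenzylation and oxidation of the 2′,5′-hydroquinone would finish the synthesis.
- In favour: one step joins both halves and forms C3–C1′ directly, and ring B arrives with its oxygen pattern in place. On convergence and on the number of steps after the union this alternative is the better of the two.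
- Against:
  - The second stereocentre (C4) is made only to be erased.
  - Facial control rests on a chiral Lewis acid that is normally needed in near-stoichiometric amount. Here it has to cope with the 5-OMe next to the cationic carbon and with a prenyl group flanking the oxygen that must close the ring.
  - The prenyl alkenes of A2 and A3 are themselves nucleophiles toward the activated quinone.
  - The C–O cleavage and the debenzylations cannot use H2 over palladium because of the prenyl groups.
  - A2 still requires its own answer to the C6/C8 question.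
- Comparison: structurally A1 holds the whole skeleton, whereas the chosen plan grows ring B last. Mechanistically a stepwise cationic cycloaddition under a strong Lewis acid with alkenes present stands against a copper-mediated C–O coupling on a substrate that has no alkene yet. The route is shorter in principle, but its end-game is the less safe.

**Alternative 2:** C6–C1″ and C3′–C1‴ are cut together. Phenol A4 would come from bis(1,1-dimethylallyl) ether A5 by two aromatic Claisen shifts.

- In favour: one thermal operation places both prenyl groups, and the regiochemistry is unambiguous because C6 is the only free ortho position of O5 and C3′ the only one of O2′. On ring A this is the same argument as for step 9, so it is the equal of the chosen plan there. On prenyl economy it is better: two groups in one step, and the alkenes appear late.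
- Against:
  - It does not address C3, so the (3R)-isoflavan core would need a separate asymmetric step.
  - A4 has two free phenols, of which only O5 is to be methylated.
  - Ring B must be oxidised to the quinone in the presence of the equally electron-rich ring A and two alkenes.
  - Four oxygens must be told apart by protecting groups.
- Comparison: structurally it only decorates a finished isoflavan. Mechanistically two concerted [3,3] shifts need no catalyst and are as reliable as step 9. What it saves on the ring B prenyl branch it spends on phenol differentiation and on the final oxidation.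

**Alternative 3:** Four bonds of ring A are cut (C4a–C8a, C5–C6, C6–C7, C8–C8a). Phenol A6 would come from diazo enone A7 and methoxyalkyne A8.

- Forward key step: irradiation of A7 causes a Wolff shift to a vinylketene, which adds [2+2] to the electron-rich alkyne of A8. The cyclobutenone opens (4π), recloses (6π) and tautomerises to the phenol. Desilylation and closure of O1–C2 would follow, then oxidation of ring B.
- In favour: every substituent of ring A, including the free OH on C8a needed for pyran closure, is fixed by the connectivity of the partners. No C6/C8 question arises, so on regiochemical certainty it is the equal of the chosen plan. It is convergent and needs no metal.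
- Against:
  - C3 must already be present in A8 as a benzylic stereocentre next to an electron-rich arene, which needs its own asymmetric synthesis.
  - Ring B is carried as a tetra-oxygenated arene and must be oxidised late beside ring A.
  - The carbene from A7 has a prenyl CH2 next to it, so a 1,2-hydrogen shift can compete with the Wolff shift.
  - The prenyl alkenes of both partners can act as ketenophiles.
  - 1-Methoxyalkynes are labile.
  - The benzannulation usually wants one partner in excess, and here both are advanced.
- Comparison: the chosen plan buys ring A as a cheap arene, whereas this plan builds it from two multistep fragments. It is therefore longer, although its key step forms more bonds.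

Key step: step 5

Assumptions on the chemistry:
- The sense of induction of the diamine–copper catalyst cannot be read from the substrate. The (1S,2S) label in step 5 stands for whichever antipode of the ligand delivers (3R)-7, to be fixed on a small scale.
- Prenyl chloride is used as the source of the ring B prenyl group, because allylic bromides tend to homocouple on zerovalent barium.
- 23 forms as both epimers at its carbinol carbon. Both converge in step 15, so the mixture is used.

## Route

Step 1
Reactants: 1 3,5-dibromo-4-methylphenol
Product: 2 1,3-dibromo-5-(methoxymethoxy)-2-methylbenzene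
Conditions: NaH, chloromethyl methyl ether, THF/DMF, 0 °C to rt
Reagents that add atoms: chloromethyl methyl ether, COCCl
Why: Williamson-type O-alkylation of the sodium phenoxide; the methoxymethyl acetal is chosen because it tolerates hydride, carbonate at 70–80 °C, palladium and organolithium and leaves under acid at the end.

Step 2
Reactants: 2 1,3-dibromo-5-(methoxymethoxy)-2-methylbenzene
Product: 3 1,3-dibromo-2-(bromomethyl)-5-(methoxymethoxy)benzene
Conditions: N-bromosuccinimide (1.05 equiv), AIBN (cat.), PhCF3, 80 °C
Reagents that add atoms: N-bromosuccinimide, O=C1CCC(=O)N1Br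
Why: Wohl–Ziegler radical bromination at the only benzylic C–H bonds; the two ring bromines and the low bromine concentration in a non-polar solvent disfavour ionic ring bromination, and one equivalent stops at the monobromide.

Step 3
Reactants: 3 1,3-dibromo-2-(bromomethyl)-5-(methoxymethoxy)benzene; 4 diethyl propanedioate (diethyl malonate)
Product: 5 diethyl 2-{[2,6-dibromo-4-(methoxymethoxy)phenyl]methyl}propanedioate
Conditions: NaH, 4 (2.5 equiv), THF, 0 °C to rt
Reagents that add atoms: none
Why: Malonic ester alkylation (SN2) of a benzylic bromide activated by the para oxygen; the excess of malonate and the bulk of the 2,6-dibromobenzyl group should suppress a second alkylation.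

Step 4
Reactants: 5 diethyl 2-{[2,6-dibromo-4-(methoxymethoxy)phenyl]methyl}propanedioate
Product: 6 2-{[2,6-dibromo-4-(methoxymethoxy)phenyl]methyl}propane-1,3-diol
Conditions: LiAlH4, THF, 0 °C
Reagents that add atoms: none
Why: Hydride reduction of both esters to the 2-substituted propane-1,3-diol; at 0 °C the aryl bromides and the acetal are not touched.

Step 5
Reactants: 6 2-{[2,6-dibromo-4-(methoxymethoxy)phenyl]methyl}propane-1,3-diol
Product: 7 [(3R)-5-bromo-7-(methoxymethoxy)-3,4-dihydro-2H-chromen-3-yl]methanol
Conditions: CuI (10 mol %), (1S,2S)-N,N′-dimethyl-1,2-diphenylethane-1,2-diamine (20 mol %), Cs2CO3 (2 equiv), 1,4-dioxane (0.05 M), 70 °C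
Reagents that add atoms: none
Why: Cs2CO3 turns one hydroxyl of 6 into an alkoxide on the diamine-bound monovalent copper, oxidative addition of a neighbouring C–Br bond gives a trivalent copper aryl alkoxide, and reductive elimination forms O1–C8a and returns monovalent copper. The closest known reaction type is the copper/chiral diamine desymmetrising intramolecular Ullmann etherification of 2-(2-halobenzyl)propane-1,3-diols to 3-(hydroxymethyl)chromans, a class to which 6 belongs. Ring C closes in a 6-exo mode, with the oxygen, C2, C3, C4 and C4a as the tether and the breaking C–Br bond outside the new ring. C3 is the only new stereocentre and is set by the ligand: the two CH2OH arms are enantiotopic, and in the copper-containing transition state the prochiral carbon lies two atoms from the metal, where the C2-symmetric diamine can tell one arm from the other. Only this enantiotopic-group selectivity is required, because the two bromides are exchanged by rotation about the C4–C4a bond and either one gives the same product from a given arm. Over-reaction is excluded by the substrate, since closure of the second arm onto C5 would need a bridged ring across the arene, and intermolecular etherification should be slow at this dilution. The oxygen on C7 is meta to both bromides and so does not deactivate them toward copper.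

Step 6
Reactants: 7 [(3R)-5-bromo-7-(methoxymethoxy)-3,4-dihydro-2H-chromen-3-yl]methanol
Product: 9 (3R)-3-(hydroxymethyl)-7-(methoxymethoxy)-3,4-dihydro-2H-chromen-5-ol, via pinacol boronate 8 (not isolated)
Conditions: bis(pinacolato)diboron, Pd(dppf)Cl2 (5 mol %), KOAc, 1,4-dioxane, 90 °C; then 30 % H2O2, NaOH (aq), THF, 0 °C
Reagents that add atoms: hydrogen peroxide, OO; bis(pinacolato)diboron, CC1(C)OB(OC1(C)C)B1OC(C)(C)C(C)(C)O1 (its atoms are in intermediate 8 only)
Why: Miyaura borylation of the aryl bromide followed by oxidation of the C–B bond (aryl shift from boron to oxygen in the hydroperoxide adduct) puts the oxygen exactly on C5; both stages tolerate the free primary alcohol and the acetal, and C3 is not involved.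

Step 7
Reactants: 10 2-methylbut-3-en-2-ol
Product: 11 tert-butyl 2-methylbut-3-en-2-yl carbonate
Conditions: n-BuLi, THF, −78 °C; di-tert-butyl dicarbonate, −78 °C to rt
Reagents that add atoms: di-tert-butyl dicarbonate, CC(C)(C)OC(=O)OC(=O)OC(C)(C)C
Why: Acylation of the lithium alkoxide of a tertiary allylic alcohol gives the mixed carbonate, the standard precursor of a 1,1-dimethyl-π-allyl palladium complex.

Step 8
Reactants: 9 (3R)-3-(hydroxymethyl)-7-(methoxymethoxy)-3,4-dihydro-2H-chromen-5-ol; 11 tert-butyl 2-methylbut-3-en-2-yl carbonate
Product: 12 [(3R)-7-(methoxymethoxy)-5-[(2-methylbut-3-en-2-yl)oxy]-3,4-dihydro-2H-chromen-3-yl]methanol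
Conditions: Pd(PPh3)4 (3 mol %), THF, 0 °C to rt
Reagents that add atoms: none
Why: Tsuji–Trost O-allylation: zerovalent palladium ionises 11, the tert-butoxide released after loss of CO2 deprotonates only the phenol, and the phenoxide attacks the more substituted allyl terminus to give the branched ether under kinetic control; a short reaction time avoids drift to the linear prenyl ether, and the aliphatic alcohol stays a spectator.

Step 9
Reactants: 12 [(3R)-7-(methoxymethoxy)-5-[(2-methylbut-3-en-2-yl)oxy]-3,4-dihydro-2H-chromen-3-yl]methanol
Product: 13 (3R)-3-(hydroxymethyl)-7-(methoxymethoxy)-6-(3-methylbut-2-en-1-yl)-3,4-dihydro-2H-chromen-5-ol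
Conditions: Eu(fod)3 (10 mol %), toluene, 80 °C
Reagents that add atoms: none
Why: Aromatic Claisen rearrangement: the [3,3] shift delivers the allyl terminus from O5 to C6, the only free ortho position because C4a is substituted, and the allylic inversion turns the 1,1-dimethylallyl group into prenyl; the europium Lewis acid lowers the temperature and favours the ortho over the para pathway.

Step 10
Reactants: 13 (3R)-3-(hydroxymethyl)-7-(methoxymethoxy)-6-(3-methylbut-2-en-1-yl)-3,4-dihydro-2H-chromen-5-ol
Product: 14 [(3R)-5-methoxy-7-(methoxymethoxy)-6-(3-methylbut-2-en-1-yl)-3,4-dihydro-2H-chromen-3-yl]methanol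
Conditions: MeI, K2CO3, acetone, 50 °C
Reagents that add atoms: iodomethane, CI
Why: Williamson methylation of the only phenol; carbonate deprotonates the phenol but not the primary alcohol, so O5 alone is methylated.

Step 11
Reactants: 14 [(3R)-5-methoxy-7-(methoxymethoxy)-6-(3-methylbut-2-en-1-yl)-3,4-dihydro-2H-chromen-3-yl]methanol
Product: 15 (3S)-5-methoxy-7-(methoxymethoxy)-6-(3-methylbut-2-en-1-yl)-3,4-dihydro-2H-chromene-3-carbaldehyde
Conditions: Dess–Martin periodinane, NaHCO3 (solid buffer), CH2Cl2, 0 °C to rt
Reagents that add atoms: none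
Why: Dess–Martin oxidation under buffered, non-basic conditions gives the aldehyde without enolisation; the descriptor changes to S only because CHO outranks C2, and the aldehyde is used at once.

Step 12
Reactants: 15 (3S)-5-methoxy-7-(methoxymethoxy)-6-(3-methylbut-2-en-1-yl)-3,4-dihydro-2H-chromene-3-carbaldehyde
Product: 16 (3R)-3-(2,2-dibromoethenyl)-5-methoxy-7-(methoxymethoxy)-6-(3-methylbut-2-en-1-yl)-3,4-dihydro-2H-chromene
Conditions: PPh3, CBr4, Zn, CH2Cl2, rt (ylide pre-formed); then 15, 0 °C
Reagents that add atoms: carbon tetrabromide, BrC(Br)(Br)Br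
Why: Ramirez dibromo-olefination (first stage of the Corey–Fuchs sequence); pre-forming the ylide with zinc keeps the medium free of acid and of strong base, so the Wittig reaction should outrun enolisation and leave C3, the acetal and the prenyl group untouched.

Step 13
Reactants: 17 1-chloro-3-methylbut-2-ene (prenyl chloride); 18 3,4-di-tert-butoxycyclobut-3-ene-1,2-dione
Product: 21 3-tert-butoxy-4-(3-methylbut-2-en-1-yl)cyclobut-3-ene-1,2-dione, via prenylbarium chloride 19 (not isolated), via hydroxycyclobutenone adduct 20 (not isolated)
Conditions: BaI2, Li, biphenyl, THF, rt (gives zerovalent barium); 17, −78 °C; 18, −78 °C; then trifluoroacetic anhydride, −78 to 0 °C; NaHCO3 (aq)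
Reagents that add atoms: barium (from BaI2), [Ba] (in intermediate 19 only)
Why: Allylbarium reagents made at −78 °C add to carbonyl groups through their less substituted carbon, so 1,2-addition to a squarate carbonyl gives the linear prenyl carbinol 20; trifluoroacetylation and ionisation, with loss of the tert-butyl group of the distal enol ether as isobutene, is the standard conversion of squarate adducts into 3-alkoxy-4-alkylcyclobutenediones.

Step 14
Reactants: 16 (3R)-3-(2,2-dibromoethenyl)-5-methoxy-7-(methoxymethoxy)-6-(3-methylbut-2-en-1-yl)-3,4-dihydro-2H-chromene; 21 3-tert-butoxy-4-(3-methylbut-2-en-1-yl)cyclobut-3-ene-1,2-dione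
Product: 23 3-tert-butoxy-4-hydroxy-4-{[(3R)-5-methoxy-7-(methoxymethoxy)-6-(3-methylbut-2-en-1-yl)-3,4-dihydro-2H-chromen-3-yl]ethynyl}-2-(3-methylbut-2-en-1-yl)cyclobut-2-en-1-one (both epimers at the carbinol carbon), via lithium acetylide 22 (not isolated)
Conditions: n-BuLi (2.05 equiv), THF, −78 to −20 °C; then 21, −78 °C; NH4Cl (aq), −78 °C
Reagents that add atoms: n-butyllithium, [Li]CCCC (its lithium is in intermediate 22 only)
Why: Second stage of the Corey–Fuchs sequence (Br/Li exchange, Fritsch–Buttenberg–Wiechell shift, deprotonation) gives acetylide 22, which adds to the ketone-like carbonyl of 21 next to the C–O-tert-butyl carbon and not to the vinylogous ester carbonyl; at −78 °C addition to the strained dione should outrun proton abstraction from its allylic CH2, and the new carbinol centre is inconsequential.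

Step 15
Reactants: 23 3-tert-butoxy-4-hydroxy-4-{[(3R)-5-methoxy-7-(methoxymethoxy)-6-(3-methylbut-2-en-1-yl)-3,4-dihydro-2H-chromen-3-yl]ethynyl}-2-(3-methylbut-2-en-1-yl)cyclobut-2-en-1-one
Product: 24 2-tert-butoxy-5-[(3R)-5-methoxy-7-(methoxymethoxy)-6-(3-methylbut-2-en-1-yl)-3,4-dihydro-2H-chromen-3-yl]-3-(3-methylbut-2-en-1-yl)cyclohexa-2,5-diene-1,4-dione
Conditions: toluene (degassed, 0.02 M), 110 °C
Reagents that add atoms: none
Why: Moore rearrangement: 4π ring opening with the hydroxyl turning outward gives an enynyl ketene, whose ketene carbon bonds to the alkyne carbon attached to C3 (forming C1′–C2′), and hydrogen transfer from the hydroxyl to the ring radical at C6′ gives the quinone; an alkyl-substituted alkyne favours six- over five-membered closure, and the substitution pattern of ring B follows from the connectivity of 23.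

Step 16
Reactants: 24 2-tert-butoxy-5-[(3R)-5-methoxy-7-(methoxymethoxy)-6-(3-methylbut-2-en-1-yl)-3,4-dihydro-2H-chromen-3-yl]-3-(3-methylbut-2-en-1-yl)cyclohexa-2,5-diene-1,4-dione
Product: 25 2-hydroxy-5-[(3R)-7-hydroxy-5-methoxy-6-(3-methylbut-2-en-1-yl)-3,4-dihydro-2H-chromen-3-yl]-3-(3-methylbut-2-en-1-yl)cyclohexa-2,5-diene-1,4-dione (CNP0148998.1)
Conditions: 3 M HCl (aq), THF/i-PrOH, 40 °C
Reagents that add atoms: none
Why: Acid cleaves the tert-butyl vinylogous ester by ionisation at the tert-butyl carbon and hydrolyses the methoxymethyl acetal, both with retention of the ring oxygens; a hindered alcohol cosolvent avoids re-etherification of the hydroxyquinone, and no base is used once ring B exists, so C3 is not at risk.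

## Compound list

1 | 3,5-dibromo-4-methylphenol | Cc1c(Br)cc(O)cc1Br | starting material
2 | 1,3-dibromo-5-(methoxymethoxy)-2-methylbenzene | COCOc1cc(Br)c(C)c(Br)c1 | intermediate
3 | 1,3-dibromo-2-(bromomethyl)-5-(methoxymethoxy)benzene | COCOc1cc(Br)c(CBr)c(Br)c1 | intermediate
4 | diethyl propanedioate (diethyl malonate) | CCOC(=O)CC(=O)OCC | starting material
5 | diethyl 2-{[2,6-dibromo-4-(methoxymethoxy)phenyl]methyl}propanedioate | CCOC(=O)C(Cc1c(Br)cc(OCOC)cc1Br)C(=O)OCC | intermediate
6 | 2-{[2,6-dibromo-4-(methoxymethoxy)phenyl]methyl}propane-1,3-diol | COCOc1cc(Br)c(CC(CO)CO)c(Br)c1 | intermediate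
7 | [(3R)-5-bromo-7-(methoxymethoxy)-3,4-dihydro-2H-chromen-3-yl]methanol | COCOc1cc(Br)c2C[C@H](CO)COc2c1 | intermediate
8 | [(3R)-7-(methoxymethoxy)-5-(4,4,5,5-tetramethyl-1,3,2-dioxaborolan-2-yl)-3,4-dihydro-2H-chromen-3-yl]methanol | COCOc1cc(B3OC(C)(C)C(C)(C)O3)c2C[C@H](CO)COc2c1 | intermediate (not isolated)
9 | (3R)-3-(hydroxymethyl)-7-(methoxymethoxy)-3,4-dihydro-2H-chromen-5-ol | COCOc1cc(O)c2C[C@H](CO)COc2c1 | intermediate
10 | 2-methylbut-3-en-2-ol | CC(C)(O)C=C | starting material
11 | tert-butyl 2-methylbut-3-en-2-yl carbonate | CC(C)(C)OC(=O)OC(C)(C)C=C | intermediate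
12 | [(3R)-7-(methoxymethoxy)-5-[(2-methylbut-3-en-2-yl)oxy]-3,4-dihydro-2H-chromen-3-yl]methanol | COCOc1cc(OC(C)(C)C=C)c2C[C@H](CO)COc2c1 | intermediate
13 | (3R)-3-(hydroxymethyl)-7-(methoxymethoxy)-6-(3-methylbut-2-en-1-yl)-3,4-dihydro-2H-chromen-5-ol | COCOc1c(CC=C(C)C)c(O)c2C[C@H](CO)COc2c1 | intermediate
14 | [(3R)-5-methoxy-7-(methoxymethoxy)-6-(3-methylbut-2-en-1-yl)-3,4-dihydro-2H-chromen-3-yl]methanol | COCOc1c(CC=C(C)C)c(OC)c2C[C@H](CO)COc2c1 | intermediate
15 | (3S)-5-methoxy-7-(methoxymethoxy)-6-(3-methylbut-2-en-1-yl)-3,4-dihydro-2H-chromene-3-carbaldehyde | COCOc1c(CC=C(C)C)c(OC)c2C[C@H](C=O)COc2c1 | intermediate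
16 | (3R)-3-(2,2-dibromoethenyl)-5-methoxy-7-(methoxymethoxy)-6-(3-methylbut-2-en-1-yl)-3,4-dihydro-2H-chromene | COCOc1c(CC=C(C)C)c(OC)c2C[C@H](C=C(Br)Br)COc2c1 | intermediate
17 | 1-chloro-3-methylbut-2-ene (prenyl chloride) | CC(C)=CCCl | starting material
18 | 3,4-di-tert-butoxycyclobut-3-ene-1,2-dione | CC(C)(C)OC1=C(OC(C)(C)C)C(=O)C1=O | starting material
19 | (3-methylbut-2-en-1-yl)barium chloride | CC(C)=CC[Ba]Cl | intermediate (not isolated)
20 | 2,3-di-tert-butoxy-4-hydroxy-4-(3-methylbut-2-en-1-yl)cyclobut-2-en-1-one (racemic, present as its barium alkoxide) | CC(C)=CCC1(O)C(OC(C)(C)C)=C(OC(C)(C)C)C1=O | intermediate (not isolated)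
21 | 3-tert-butoxy-4-(3-methylbut-2-en-1-yl)cyclobut-3-ene-1,2-dione | CC(C)=CCC1=C(OC(C)(C)C)C(=O)C1=O | intermediate
22 | {[(3R)-5-methoxy-7-(methoxymethoxy)-6-(3-methylbut-2-en-1-yl)-3,4-dihydro-2H-chromen-3-yl]ethynyl}lithium | COCOc1c(CC=C(C)C)c(OC)c2C[C@H](C#C[Li])COc2c1 | intermediate (not isolated)
23 | 3-tert-butoxy-4-hydroxy-4-{[(3R)-5-methoxy-7-(methoxymethoxy)-6-(3-methylbut-2-en-1-yl)-3,4-dihydro-2H-chromen-3-yl]ethynyl}-2-(3-methylbut-2-en-1-yl)cyclobut-2-en-1-one (both epimers at the carbinol carbon) | COCOc1c(CC=C(C)C)c(OC)c2C[C@H](C#CC3(O)C(OC(C)(C)C)=C(CC=C(C)C)C3=O)COc2c1 | intermediate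
24 | 2-tert-butoxy-5-[(3R)-5-methoxy-7-(methoxymethoxy)-6-(3-methylbut-2-en-1-yl)-3,4-dihydro-2H-chromen-3-yl]-3-(3-methylbut-2-en-1-yl)cyclohexa-2,5-diene-1,4-dione | COCOc1c(CC=C(C)C)c(OC)c2C[C@H](C3=CC(=O)C(OC(C)(C)C)=C(CC=C(C)C)C3=O)COc2c1 | intermediate
25 | 2-hydroxy-5-[(3R)-7-hydroxy-5-methoxy-6-(3-methylbut-2-en-1-yl)-3,4-dihydro-2H-chromen-3-yl]-3-(3-methylbut-2-en-1-yl)cyclohexa-2,5-diene-1,4-dione | COc1c(CC=C(C)C)c(O)cc2c1C[C@H](C1=CC(=O)C(O)=C(CC=C(C)C)C1=O)CO2 | target

## Step count and least certain steps

Total step count: 16. Step 7 prepares reagent 11 and step 13 prepares fragment 21.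
Longest linear sequence: 14 steps from 1 to 25 (steps 1–6, 8–12 and 14–16).

**Step 5 (key step).** The most likely failure is weak discrimination between the two enantiotopic arms. It would be aggravated if oxidative addition of the aryl bromide is slow enough to force a higher temperature, and some reductive loss of bromine may accompany it. The fallback separates stereocontrol from ring closure, sets out from 6 and returns at 7:
- A lipase-mediated mono-acetylation with vinyl acetate (enzyme selected for this sense) should give (2R)-2-{[2,6-dibromo-4-(methoxymethoxy)phenyl]methyl}-3-hydroxypropyl acetate F1.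
- Silylation of the free arm (tert-butyldiphenylsilyl chloride, imidazole) gives (2S)-3-[(tert-butyldiphenylsilyl)oxy]-2-{[2,6-dibromo-4-(methoxymethoxy)phenyl]methyl}propyl acetate F2.
- Methanolysis (K2CO3, MeOH) frees the other arm as (2S)-3-[(tert-butyldiphenylsilyl)oxy]-2-{[2,6-dibromo-4-(methoxymethoxy)phenyl]methyl}propan-1-ol F3.
- A non-asymmetric copper etherification (CuI, 1,10-phenanthroline, Cs2CO3, toluene, 100 °C) forms the same O1–C8a bond and gives tert-butyl{[(3S)-5-bromo-7-(methoxymethoxy)-3,4-dihydro-2H-chromen-3-yl]methoxy}diphenylsilane F4.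
- Bu4NF then releases 7.

**Step 2.** The most likely failure is hydrogen abstraction from the OCH2O group or cleavage of the acetal by HBr, together with ionic bromination ortho to the ether. The fallback changes the protecting-group logic, sets out from 1 and returns at 6:
- Pivaloylation gives 3,5-dibromo-4-methylphenyl 2,2-dimethylpropanoate F5, whose ester deactivates the ring and has no abstractable hydrogen next to oxygen.
- Radical bromination gives 3,5-dibromo-4-(bromomethyl)phenyl 2,2-dimethylpropanoate F6.
- Malonate alkylation gives diethyl 2-{[2,6-dibromo-4-(2,2-dimethylpropanoyloxy)phenyl]methyl}propanedioate F7.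
- LiAlH4 reduces the malonate and removes the pivalate in one operation to give 2-[(2,6-dibromo-4-hydroxyphenyl)methyl]propane-1,3-diol F8.
- The phenol alone is then converted to its methoxymethyl ether (K2CO3, chloromethyl methyl ether, acetone) to reach 6.

**Step 13.** The most likely failure is bonding of the prenyl metal through its tertiary carbon, or homocoupling during barium insertion, either of which would erode the linear prenyl pattern. The fallback installs the alkene geometry-free and builds the trisubstituted olefin afterwards, sets out from 18 and returns at 21: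
- Allylmagnesium bromide adds to give 2,3-di-tert-butoxy-4-hydroxy-4-(prop-2-en-1-yl)cyclobut-2-en-1-one F9.
- Trifluoroacetic anhydride converts it to 3-tert-butoxy-4-(prop-2-en-1-yl)cyclobut-3-ene-1,2-dione F10.
- Cross metathesis with 2-methylbut-2-ene (second-generation Grubbs catalyst) gives 21.

**Step 12 (with the aldehyde of step 11).** The most likely failure is erosion of configuration at C3 by enolisation or by ring opening through loss of the aryloxide while the hindered aldehyde reacts slowly, or loss of the acetal if acidic phosphonium bromide species are present. The fallback replaces the phosphorus chemistry with a cold, one-step homologation, sets out from 15 and returns at 23: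
- The Colvin rearrangement with TMSC(Li)N2 in THF at −78 °C gives (3R)-3-ethynyl-5-methoxy-7-(methoxymethoxy)-6-(3-methylbut-2-en-1-yl)-3,4-dihydro-2H-chromene F11.
- One equivalent of n-BuLi converts F11 into 22, which adds to 21 to give 23.

**Step 16.** The most likely failure is acid-promoted closure of a prenyl group onto its neighbouring OH during the slower acetal hydrolysis, on a compound that by then holds two such pairs and the quinone. The fallback removes the acetal before ring B exists, sets out from 16 and returns at 25:
- HCl in MeOH at rt gives (3R)-3-(2,2-dibromoethenyl)-5-methoxy-6-(3-methylbut-2-en-1-yl)-3,4-dihydro-2H-chromen-7-ol F12.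
- n-BuLi (3.05 equiv) gives the dilithium phenoxide acetylide F13.
- F13 adds to 21 to give 3-tert-butoxy-4-hydroxy-4-{[(3R)-7-hydroxy-5-methoxy-6-(3-methylbut-2-en-1-yl)-3,4-dihydro-2H-chromen-3-yl]ethynyl}-2-(3-methylbut-2-en-1-yl)cyclobut-2-en-1-one F14.
- Thermolysis in toluene gives 2-tert-butoxy-5-[(3R)-7-hydroxy-5-methoxy-6-(3-methylbut-2-en-1-yl)-3,4-dihydro-2H-chromen-3-yl]-3-(3-methylbut-2-en-1-yl)cyclohexa-2,5-diene-1,4-dione F15.
- A brief treatment with trifluoroacetic acid in CH2Cl2 at 0 °C removes only the tert-butyl group and gives 25.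

## Further compounds

F1 | step 5 | (2R)-2-{[2,6-dibromo-4-(methoxymethoxy)phenyl]methyl}-3-hydroxypropyl acetate | COCOc1cc(Br)c(C[C@H](CO)COC(C)=O)c(Br)c1
F2 | step 5 | (2S)-3-[(tert-butyldiphenylsilyl)oxy]-2-{[2,6-dibromo-4-(methoxymethoxy)phenyl]methyl}propyl acetate | COCOc1cc(Br)c(C[C@H](CO[Si](c2ccccc2)(c2ccccc2)C(C)(C)C)COC(C)=O)c(Br)c1
F3 | step 5 | (2S)-3-[(tert-butyldiphenylsilyl)oxy]-2-{[2,6-dibromo-4-(methoxymethoxy)phenyl]methyl}propan-1-ol | COCOc1cc(Br)c(C[C@H](CO[Si](c2ccccc2)(c2ccccc2)C(C)(C)C)CO)c(Br)c1
F4 | step 5 | tert-butyl{[(3S)-5-bromo-7-(methoxymethoxy)-3,4-dihydro-2H-chromen-3-yl]methoxy}diphenylsilane | COCOc1cc(Br)c2C[C@H](CO[Si](c3ccccc3)(c3ccccc3)C(C)(C)C)COc2c1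
F5 | step 2 | 3,5-dibromo-4-methylphenyl 2,2-dimethylpropanoate | Cc1c(Br)cc(OC(=O)C(C)(C)C)cc1Br
F6 | step 2 | 3,5-dibromo-4-(bromomethyl)phenyl 2,2-dimethylpropanoate | BrCc1c(Br)cc(OC(=O)C(C)(C)C)cc1Br
F7 | step 2 | diethyl 2-{[2,6-dibromo-4-(2,2-dimethylpropanoyloxy)phenyl]methyl}propanedioate | CCOC(=O)C(Cc1c(Br)cc(OC(=O)C(C)(C)C)cc1Br)C(=O)OCC
F8 | step 2 | 2-[(2,6-dibromo-4-hydroxyphenyl)methyl]propane-1,3-diol | Oc1cc(Br)c(CC(CO)CO)c(Br)c1
F9 | step 13 | 2,3-di-tert-butoxy-4-hydroxy-4-(prop-2-en-1-yl)cyclobut-2-en-1-one | C=CCC1(O)C(OC(C)(C)C)=C(OC(C)(C)C)C1=O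
F10 | step 13 | 3-tert-butoxy-4-(prop-2-en-1-yl)cyclobut-3-ene-1,2-dione | C=CCC1=C(OC(C)(C)C)C(=O)C1=O
F11 | step 12 | (3R)-3-ethynyl-5-methoxy-7-(methoxymethoxy)-6-(3-methylbut-2-en-1-yl)-3,4-dihydro-2H-chromene | COCOc1c(CC=C(C)C)c(OC)c2C[C@H](C#C)COc2c1
F12 | step 16 | (3R)-3-(2,2-dibromoethenyl)-5-methoxy-6-(3-methylbut-2-en-1-yl)-3,4-dihydro-2H-chromen-7-ol | Oc1c(CC=C(C)C)c(OC)c2C[C@H](C=C(Br)Br)COc2c1
F13 | step 16 | dilithium salt of (3R)-3-ethynyl-5-methoxy-6-(3-methylbut-2-en-1-yl)-3,4-dihydro-2H-chromen-7-ol (phenoxide and acetylide) | [Li]Oc1c(CC=C(C)C)c(OC)c2C[C@H](C#C[Li])COc2c1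
F14 | step 16 | 3-tert-butoxy-4-hydroxy-4-{[(3R)-7-hydroxy-5-methoxy-6-(3-methylbut-2-en-1-yl)-3,4-dihydro-2H-chromen-3-yl]ethynyl}-2-(3-methylbut-2-en-1-yl)cyclobut-2-en-1-one | Oc1c(CC=C(C)C)c(OC)c2C[C@H](C#CC3(O)C(OC(C)(C)C)=C(CC=C(C)C)C3=O)COc2c1
F15 | step 16 | 2-tert-butoxy-5-[(3R)-7-hydroxy-5-methoxy-6-(3-methylbut-2-en-1-yl)-3,4-dihydro-2H-chromen-3-yl]-3-(3-methylbut-2-en-1-yl)cyclohexa-2,5-diene-1,4-dione | Oc1c(CC=C(C)C)c(OC)c2C[C@H](C3=CC(=O)C(OC(C)(C)C)=C(CC=C(C)C)C3=O)COc2c1
A1 | alternative 1 | (6aR,11aR)-3,9-bis(benzyloxy)-1-methoxy-2,10-bis(3-methylbut-2-en-1-yl)pterocarpan-8-ol | COc1c(CC=C(C)C)c(OCc5ccccc5)cc2c1[C@@H]3Oc4c(CC=C(C)C)c(OCc6ccccc6)c(O)cc4[C@@H]3CO2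
A2 | alternative 1 | 7-(benzyloxy)-5-methoxy-6-(3-methylbut-2-en-1-yl)-2H-chromene | COc1c(CC=C(C)C)c(OCc3ccccc3)cc2OCC=Cc12
A3 | alternative 1 | 2-(benzyloxy)-3-(3-methylbut-2-en-1-yl)cyclohexa-2,5-diene-1,4-dione | O=C1C=CC(=O)C(CC=C(C)C)=C1OCc1ccccc1
A4 | alternative 2 | (3R)-3-[2-hydroxy-5-methoxy-4-(methoxymethoxy)-3-(3-methylbut-2-en-1-yl)phenyl]-7-(methoxymethoxy)-6-(3-methylbut-2-en-1-yl)-3,4-dihydro-2H-chromen-5-ol | Oc1c(CC=C(C)C)c(OCOC)cc2c1C[C@H](c1cc(OC)c(OCOC)c(CC=C(C)C)c1O)CO2
A5 | alternative 2 | (3R)-3-[5-methoxy-4-(methoxymethoxy)-2-[(2-methylbut-3-en-2-yl)oxy]phenyl]-7-(methoxymethoxy)-5-[(2-methylbut-3-en-2-yl)oxy]-3,4-dihydro-2H-chromene | C=CC(C)(C)Oc1cc(OCOC)cc2c1C[C@H](c1cc(OC)c(OCOC)cc1OC(C)(C)C=C)CO2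
A6 | alternative 3 | 2-[(2R)-3-[(tert-butyldimethylsilyl)oxy]-2-[2,5-dimethoxy-4-(methoxymethoxy)-3-(3-methylbut-2-en-1-yl)phenyl]propyl]-3-methoxy-5-(methoxymethoxy)-4-(3-methylbut-2-en-1-yl)phenol | Oc1cc(OCOC)c(CC=C(C)C)c(OC)c1C[C@H](c1cc(OC)c(OCOC)c(CC=C(C)C)c1OC)CO[Si](C)(C)C(C)(C)C
A7 | alternative 3 | 4-diazo-2-(methoxymethoxy)-7-methylocta-1,6-dien-3-one | C=C(OCOC)C(=O)C(=[N+]=[N-])CC=C(C)C
A8 | alternative 3 | tert-butyl({(2R)-2-[2,5-dimethoxy-4-(methoxymethoxy)-3-(3-methylbut-2-en-1-yl)phenyl]-5-methoxypent-4-yn-1-yl}oxy)dimethylsilane | COC#CC[C@H](c1cc(OC)c(OCOC)c(CC=C(C)C)c1OC)CO[Si](C)(C)C(C)(C)C
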